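## Structural features

The target is an isoflavone: a benzene ring A fused along C4a–C8a to a 4-pyranone ring C, with a 2,4-dihydroxyphenyl ring B on C3. Ring A is hexasubstituted, with hydroxyls on C5 and C7, 3-methylbut-2-enyl (prenyl) groups on C6 and C8, and the two fusion carbons. There is no stereocentre, so none stand next to each other; the only stereochemical element on the way is the geometry of the C2=C3 double bond in open-chain intermediates, and ring closure erases it. The fragile parts are the two trisubstituted prenyl alkenes, each ortho to a phenol (acid closes them to chromans; halogen electrophiles, hydrogenation and oxidants attack them), and the electron-rich polyphenol. The 2'-hydroxyl of ring B is a further hazard, because it can reach C2 and close a benzofuran in place of ring C. The real difficulty is twofold: placing four substituents on ring A without regiochemical error, and joining C4 to the crowded carbon C4a while C2 arrives at the right oxidation level. The key step uses the fact that C4 is a carbonyl carbon bonded only to C4a and C3, so it maps onto CO inserted between a ring A aryl–palladium bond and a C2–C3 alkenyl unit that already carries ring B. In the open-chain form ring A has a mirror plane through C4a and C7, so its two ortho oxygens (future O1 and O5) are equivalent and ring C can close in only one way.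

## Logic of the disconnections

**23 ⇒ 22.** The two O–Si bonds on ring B are cut. No skeletal bond changes. Keeping both ring B oxygens silylated until ring C exists removes the 2'-oxygen as a competitor for C2, and the final unmasking is done with fluoride, not with acid. The demand is that the silyl ethers survive every step from 11 to 22, including one acid step.

**22 ⇒ 20.** The O1–C2 bond of ring C is cut, and the three acetal groups of ring A are put back. The forward step is an addition–elimination at C2 of a β-methoxy enone by an ortho phenol. This reduces the bicyclic chromone to an open-chain ketone in which ring A is symmetric, so either ortho oxygen gives the same product and the C2=C3 geometry is irrelevant. The demand is an acid mild enough to cleave three aryl acetals without hydrating or cyclising the prenyl groups and without removing the silyl ethers.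

**20 ⇒ 9 + 19 + 18.** The C4a–C4 and C4–C3 bonds are cut at the carbonyl carbon. This is the most simplifying cut in the molecule: it separates a symmetric, fully substituted ring A from a C2–C3–ring B unit and supplies C4 from 19. The forward step must insert 19 before the alkenyl group is transferred, must tolerate an aryl iodide flanked by two ortho oxygens, and must not disturb the enol ether, the acetals, the silyl ethers or the prenyl alkenes.

**9 ⇒ 7 ⇒ 5 ⇒ 2 ⇒ 1.** The C–I bond and then the two ring-to-prenyl bonds (C6–C1'' and C8–C1''') are cut, each one a directed ortho-metalation followed by an electrophile (3 for the prenyl groups), and finally the three acetals. Every metalation site lies between two acetal oxygens, and the sites still free at each stage are equivalent or unique, so regiochemistry follows from symmetry. The demand is clean mono-lithiation at the ring carbon, not at a benzylic-allylic CH2, and SN2 (not SN2') delivery of the prenyl group.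

**18 ⇒ 16 ⇒ 14 ⇒ 11 + 12 ⇒ 10.** The C–B bond is cut back to a C–Br bond on the future C3, the bromine is removed to give the enol ether, and the future C2=C3 bond is cut by a methoxymethylenation of an aldehyde. The gain is that the whole C2–C3–ring B unit comes from a cheap benzaldehyde in four steps. The demand is that bromine ends up cis to the methoxy group, so that the derived vinyllithium is chelated and does not lose methoxide.

## Other disconnections considered

**Alternative 1:** Ring A is built last by a Danheiser benzannulation. The bonds cut are C8–C8a, C5–C6, C7–C8 and C4a–C5.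
- **Forward step:** irradiation of the pyranonyl diazo ketone A2 gives a vinylketene by Wolff rearrangement. This adds the siloxyalkyne A3 in a [2+2] sense; four-electron opening of the cyclobutenone and six-electron closure onto C4a then give the chromone A1.
- **In its favour:** the hexasubstituted ring A arises in one operation, and every substituent position is dictated by the connectivity of A2 and A3, not by symmetry or by metalation. Ring C is already closed, so the 2'-oxygen cannot compete for C2. No pressurised CO and no palladium are needed. On these three points it equals or betters the chosen plan, and it forms four skeletal bonds in its key step where the chosen plan forms two.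
- **Against it:** the carbene from A2 has an adjacent CH2, so a 1,2-hydrogen shift to a dienone can compete with the Wolff rearrangement. The 4-pyranone chromophore is itself photolabile. The vinyl partner is part of an electron-poor, cross-conjugated ring. A2 needs a 2-acylpyranone carrying a diazo group next to a prenyl chain, and A3 needs ynolate chemistry. Each of these is a multi-step preparation.
- **Comparison:** the step count would be clearly higher than the 11 steps of the chosen plan, and two deprotections (silyl, then acetals) still follow A1.

**Alternative 2:** Both prenyl groups are put on last by a double aromatic Claisen rearrangement. The bonds cut are C6–C1'' and C8–C1'''.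
- **Forward step:** heating the bis(1,1-dimethylallyl) ether A5 in N,N-diethylaniline should move the C5 ether group to C6 and the C7 ether group to C8, giving A4.
- **In its favour:** the isoflavone nucleus is made before any prenyl group exists. The rearrangement loses no atoms. The prenyl groups see only one later step, and only one deprotection follows A4. It uses no organometallic reagent and no CO. On the length of the end game and on the precedent for this kind of shift on flavonoid nuclei it equals or betters the chosen plan.
- **Against it:** A5 needs a tertiary ether on the chelated, hindered 5-hydroxyl. Each tertiary ether costs two steps (O-propargylation and partial hydrogenation). The C7 ether can migrate to C6 as well as to C8; the C5 ether would then have no free ortho carbon and could only go on to C8 by a second shift, which delivers a 1,1-dimethylallyl group. At the temperature required, ortho-prenyl phenols can also cyclise.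
- **Comparison:** the chosen plan fixes the prenyl positions by metalation between two oxygens, so it does not depend on a kinetic preference. The overall step count would be similar or higher once the precursors of A5 are counted.

**Alternative 3:** Ring A is folded biomimetically from a polyketide chain. The bond cut is C4a–C8a.
- **Forward step:** with Mg(OMe)2 in methanol, the central methylene of the triketo ester A7 attacks the ester carbonyl in a Claisen condensation, and aromatisation gives the deoxybenzoin A6 with both prenyl groups in place.
- **In its favour:** it needs no transition metal and no protecting group on ring A. A6 has the same local symmetry as the open-chain ketone of the chosen plan, so the later ring C closure is equally unambiguous. On the economy of ring A protecting groups it betters the chosen plan.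
- **Against it:** A7 has three ketones and several acidic positions. Aldol-type closures and O-cyclisation to pyranones compete with the Claisen mode. Placing prenyl groups on two defined carbons of such a chain is itself a hard problem, and the prenylated carbons are more hindered and less acidic. A6 also lacks C2, so a separate formylation–cyclisation and an acid deprotection must follow on a free, prenylated phloroglucinol.
- **Comparison:** the chosen plan brings in C4 and the C2–C3 unit in one coupling and reaches the ring-closure substrate directly. Alternative 3 would need more steps after its key step and rests on a less controllable cyclisation.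

Key step: step 9

Remark (ring B protection): ring B carries triisopropylsilyl ethers, not acetals, because a 2'-hydroxyl set free together with the ring A phenols could attack C2 and give a 3-aroylbenzofuran; the silyl ethers outlast the acid step and are removed last with fluoride.

Remark (alkene geometry): the boronate is made as the isomer with boron and methoxy cis (E descriptor), since only this isomer comes from a vinyllithium that is held by O–Li chelation and cannot lose LiOMe by anti elimination; the enone 20 is then Z, and ring closure erases the geometry.

Remark (assumption): enol ether 14 is expected as an E/Z mixture and is listed as its E isomer; both isomers pass through the same dibromo ether 15, and 16 is assumed to form with bromine cis to methoxy, as is usual for 2-bromo enol ethers made by bromination–dehydrobromination.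

## Route

Step 1
Reactants: 1 phloroglucinol (benzene-1,3,5-triol)
Product: 2 1,3,5-tris(methoxymethoxy)benzene
Conditions: NaH, MOMCl, DMF, 0 °C to rt
Reagents that add atoms: chloromethyl methyl ether (MOMCl), COCCl
Why: Williamson-type O-alkylation of the triphenoxide with a hard chloromethyl ether; O-alkylation should dominate over C-alkylation with this electrophile.

Step 2
Reactants: 2 1,3,5-tris(methoxymethoxy)benzene; 3 prenyl bromide (1-bromo-3-methylbut-2-ene)
Product: 5 1,3,5-tris(methoxymethoxy)-2-(3-methylbut-2-enyl)benzene, via aryllithium 4 (not isolated)
Conditions: n-BuLi, THF, 0 °C; then CuBr·SMe2 (10 mol %), 3, −78 °C to rt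
Reagents that add atoms: none
Why: Directed ortho-metalation between two acetal oxygens (all three ring positions are equivalent) followed by copper-mediated allylic substitution, which should favour SN2 attack at the primary carbon of 3.

Step 3
Reactants: 5 1,3,5-tris(methoxymethoxy)-2-(3-methylbut-2-enyl)benzene; 3 prenyl bromide
Product: 7 1,3,5-tris(methoxymethoxy)-2,4-bis(3-methylbut-2-enyl)benzene, via aryllithium 6 (not isolated)
Conditions: n-BuLi, THF, 0 °C; then CuBr·SMe2 (10 mol %), 3, −78 °C to rt
Reagents that add atoms: none
Why: Second directed ortho-metalation; the two remaining ring hydrogens are equivalent and each lies between two acetal oxygens, which should outcompete deprotonation of the benzylic-allylic CH2.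

Step 4
Reactants: 7 1,3,5-tris(methoxymethoxy)-2,4-bis(3-methylbut-2-enyl)benzene
Product: 9 2-iodo-1,3,5-tris(methoxymethoxy)-4,6-bis(3-methylbut-2-enyl)benzene, via aryllithium 8 (not isolated)
Conditions: n-BuLi, THF, 0 °C; then I2, THF, −78 °C
Reagents that add atoms: iodine, II
Why: Third directed ortho-metalation at the only ring hydrogen left, then iodinolysis of the aryllithium, which at −78 °C should be far faster than any reaction of iodine with the prenyl alkenes.

Step 5
Reactants: 10 2,4-dihydroxybenzaldehyde
Product: 11 2,4-bis(triisopropylsilyloxy)benzaldehyde
Conditions: TIPSCl, imidazole, DMF, rt to 40 °C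
Reagents that add atoms: chlorotriisopropylsilane (TIPSCl), CC(C)[Si](Cl)(C(C)C)C(C)C
Why: Imidazole-promoted silylation of both phenols; gentle warming should overcome the hydrogen bond of the ortho hydroxyl to the aldehyde.

Step 6
Reactants: 11 2,4-bis(triisopropylsilyloxy)benzaldehyde; 12 (methoxymethyl)triphenylphosphonium chloride
Product: 14 1-[(E)-2-methoxyethenyl]-2,4-bis(triisopropylsilyloxy)benzene (Z isomer expected alongside and used together with it), via ylide 13 (not isolated)
Conditions: 12, NaN(SiMe3)2, THF, 0 °C; then 11, 0 °C to rt
Reagents that add atoms: none
Why: Wittig methoxymethylenation of an aromatic aldehyde; the amide base is non-nucleophilic at silicon, so the aryl silyl ethers should stay on.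

Step 7
Reactants: 14 1-[(E)-2-methoxyethenyl]-2,4-bis(triisopropylsilyloxy)benzene
Product: 16 1-[(Z)-1-bromo-2-methoxyethenyl]-2,4-bis(triisopropylsilyloxy)benzene, via dibromo ether 15 (not isolated)
Conditions: Br2 (1.0 equiv), CH2Cl2, −78 °C; then DBU, −78 °C to rt
Reagents that add atoms: bromine, BrBr
Why: Electrophilic addition of bromine to the enol ether, the most nucleophilic site, gives the α-bromo ether; its bromide ionises readily to the oxocarbenium ion, which loses the acidic benzylic proton (bromination–dehydrobromination), and the preference of bromine and oxygen for a cis arrangement should give the Z isomer.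

Step 8
Reactants: 16 1-[(Z)-1-bromo-2-methoxyethenyl]-2,4-bis(triisopropylsilyloxy)benzene
Product: 18 2-{(E)-1-[2,4-bis(triisopropylsilyloxy)phenyl]-2-methoxyethenyl}-4,4,5,5-tetramethyl-1,3,2-dioxaborolane, via vinyllithium 17 (not isolated)
Conditions: t-BuLi (2.1 equiv), Et2O, −78 °C; then i-PrOBpin, −78 °C to rt; aq NH4Cl
Reagents that add atoms: 2-isopropoxy-4,4,5,5-tetramethyl-1,3,2-dioxaborolane (i-PrOBpin), CC(C)OB1OC(C)(C)C(C)(C)O1
Why: Bromine–lithium exchange with retention of geometry gives a vinyllithium whose lithium is cis to methoxy and chelated by it, so anti elimination of LiOMe is not available; trapping with the borate ester and loss of isopropoxide gives the pinacol boronate with the same geometry.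

Step 9
Reactants: 9 2-iodo-1,3,5-tris(methoxymethoxy)-4,6-bis(3-methylbut-2-enyl)benzene; 19 carbon monoxide; 18 2-{(E)-1-[2,4-bis(triisopropylsilyloxy)phenyl]-2-methoxyethenyl}-4,4,5,5-tetramethyl-1,3,2-dioxaborolane
Product: 20 (Z)-2-[2,4-bis(triisopropylsilyloxy)phenyl]-3-methoxy-1-[2,4,6-tris(methoxymethoxy)-3,5-bis(3-methylbut-2-enyl)phenyl]prop-2-en-1-one
Conditions: Pd(OAc)2 (5 mol %), P(1-Ad)2(n-Bu) (10 mol %), K3PO4, H2O (5 equiv), CO (5 bar), 1,4-dioxane, 80 °C
Reagents that add atoms: none
Why: Zerovalent palladium, formed from Pd(OAc)2 and the phosphine, inserts into the C–I bond of 9; CO then coordinates and inserts to give a divalent aroylpalladium iodide, which forms the C4a–C4 bond. Base-assisted transmetalation with 18 and reductive elimination form the C4–C3 bond and release 20 with the alkene geometry retained. The closest known reaction type is the carbonylative Suzuki–Miyaura coupling of aryl iodides with alkenylboron reagents, which is established chemistry. No ring is closed and no stereocentre is formed, so neither a mode of closure nor a controlling element applies. The selectivity needed is carbonylative over direct coupling: the two ortho acetal oxygens, buttressed by the prenyl groups, slow transmetalation at the arylpalladium stage, while insertion of the small CO ligand into an electron-rich aryl–palladium bond is fast and is further favoured by the CO pressure. The bulky, electron-rich phosphine keeps palladium monoligated and active towards the hindered iodide under CO. The weakly basic medium should leave the acetals, the silyl ethers, the enol ether and both prenyl alkenes untouched, and a Heck pathway on the trisubstituted alkenes is not expected.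

Step 10
Reactants: 20 (Z)-2-[2,4-bis(triisopropylsilyloxy)phenyl]-3-methoxy-1-[2,4,6-tris(methoxymethoxy)-3,5-bis(3-methylbut-2-enyl)phenyl]prop-2-en-1-one
Product: 22 3-[2,4-bis(triisopropylsilyloxy)phenyl]-5,7-dihydroxy-6,8-bis(3-methylbut-2-enyl)chromen-4-one, via triphenol enone 21 (not isolated)
Conditions: HCl (1.25 M in MeOH), THF, 40 °C
Reagents that add atoms: none
Why: Acid-catalysed transacetalisation to methanol removes the three aryl acetals, those ortho to the ketone first; a freed ortho phenol adds to C2 of the protonated β-methoxy enone (6-endo oxa-Michael addition) and methanol is lost, an addition–elimination that gives the chromone whichever of the two equivalent oxygens reacts, while the silyl ether on the 2'-oxygen blocks benzofuran closure and aryl triisopropylsilyl ethers should resist dilute methanolic HCl.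

Step 11
Reactants: 22 3-[2,4-bis(triisopropylsilyloxy)phenyl]-5,7-dihydroxy-6,8-bis(3-methylbut-2-enyl)chromen-4-one
Product: 23 3-(2,4-dihydroxyphenyl)-5,7-dihydroxy-6,8-bis(3-methylbut-2-enyl)chromen-4-one (target)
Conditions: Bu4NF, AcOH, THF, 0 °C
Reagents that add atoms: none
Why: Fluoride-induced cleavage of the two aryl silyl ethers with phenoxide as leaving group; acetic acid buffering keeps the medium near neutral, so neither the chromone nor the prenyl groups should be affected.

## Compound list

1 | phloroglucinol (benzene-1,3,5-triol) | Oc1cc(O)cc(O)c1 | starting material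
2 | 1,3,5-tris(methoxymethoxy)benzene | COCOc1cc(OCOC)cc(OCOC)c1 | intermediate
3 | prenyl bromide (1-bromo-3-methylbut-2-ene) | CC(C)=CCBr | starting material
4 | 2,4,6-tris(methoxymethoxy)phenyllithium | [Li]c1c(OCOC)cc(OCOC)cc1OCOC | intermediate
5 | 1,3,5-tris(methoxymethoxy)-2-(3-methylbut-2-enyl)benzene | COCOc1cc(OCOC)cc(OCOC)c1CC=C(C)C | intermediate
6 | 2,4,6-tris(methoxymethoxy)-3-(3-methylbut-2-enyl)phenyllithium | [Li]c1c(OCOC)cc(OCOC)c(CC=C(C)C)c1OCOC | intermediate
7 | 1,3,5-tris(methoxymethoxy)-2,4-bis(3-methylbut-2-enyl)benzene | COCOc1cc(OCOC)c(CC=C(C)C)c(OCOC)c1CC=C(C)C | intermediate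
8 | 2,4,6-tris(methoxymethoxy)-3,5-bis(3-methylbut-2-enyl)phenyllithium | [Li]c1c(OCOC)c(CC=C(C)C)c(OCOC)c(CC=C(C)C)c1OCOC | intermediate
9 | 2-iodo-1,3,5-tris(methoxymethoxy)-4,6-bis(3-methylbut-2-enyl)benzene | COCOc1c(I)c(OCOC)c(CC=C(C)C)c(OCOC)c1CC=C(C)C | intermediate
10 | 2,4-dihydroxybenzaldehyde | O=Cc1ccc(O)cc1O | starting material
11 | 2,4-bis(triisopropylsilyloxy)benzaldehyde | O=Cc1ccc(O[Si](C(C)C)(C(C)C)C(C)C)cc1O[Si](C(C)C)(C(C)C)C(C)C | intermediate
12 | (methoxymethyl)triphenylphosphonium chloride | COC[P+](c1ccccc1)(c1ccccc1)c1ccccc1.[Cl-] | starting material
13 | (methoxymethylene)triphenylphosphorane | COC=P(c1ccccc1)(c1ccccc1)c1ccccc1 | intermediate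
14 | 1-[(E)-2-methoxyethenyl]-2,4-bis(triisopropylsilyloxy)benzene | CO/C=C/c1ccc(O[Si](C(C)C)(C(C)C)C(C)C)cc1O[Si](C(C)C)(C(C)C)C(C)C | intermediate
15 | 1-(1,2-dibromo-2-methoxyethyl)-2,4-bis(triisopropylsilyloxy)benzene (diastereomer mixture; both centres are destroyed in the elimination) | COC(Br)C(Br)c1ccc(O[Si](C(C)C)(C(C)C)C(C)C)cc1O[Si](C(C)C)(C(C)C)C(C)C | intermediate
16 | 1-[(Z)-1-bromo-2-methoxyethenyl]-2,4-bis(triisopropylsilyloxy)benzene | CO/C=C(\Br)c1ccc(O[Si](C(C)C)(C(C)C)C(C)C)cc1O[Si](C(C)C)(C(C)C)C(C)C | intermediate
17 | (E)-1-[2,4-bis(triisopropylsilyloxy)phenyl]-2-methoxyethenyllithium | CO/C=C(\[Li])c1ccc(O[Si](C(C)C)(C(C)C)C(C)C)cc1O[Si](C(C)C)(C(C)C)C(C)C | intermediate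
18 | 2-{(E)-1-[2,4-bis(triisopropylsilyloxy)phenyl]-2-methoxyethenyl}-4,4,5,5-tetramethyl-1,3,2-dioxaborolane | CO/C=C(\B1OC(C)(C)C(C)(C)O1)c1ccc(O[Si](C(C)C)(C(C)C)C(C)C)cc1O[Si](C(C)C)(C(C)C)C(C)C | intermediate
19 | carbon monoxide | [C-]#[O+] | starting material
20 | (Z)-2-[2,4-bis(triisopropylsilyloxy)phenyl]-3-methoxy-1-[2,4,6-tris(methoxymethoxy)-3,5-bis(3-methylbut-2-enyl)phenyl]prop-2-en-1-one | CO/C=C(\C(=O)c1c(OCOC)c(CC=C(C)C)c(OCOC)c(CC=C(C)C)c1OCOC)c1ccc(O[Si](C(C)C)(C(C)C)C(C)C)cc1O[Si](C(C)C)(C(C)C)C(C)C | intermediate
21 | (Z)-2-[2,4-bis(triisopropylsilyloxy)phenyl]-3-methoxy-1-[2,4,6-trihydroxy-3,5-bis(3-methylbut-2-enyl)phenyl]prop-2-en-1-one | CO/C=C(\C(=O)c1c(O)c(CC=C(C)C)c(O)c(CC=C(C)C)c1O)c1ccc(O[Si](C(C)C)(C(C)C)C(C)C)cc1O[Si](C(C)C)(C(C)C)C(C)C | intermediate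
22 | 3-[2,4-bis(triisopropylsilyloxy)phenyl]-5,7-dihydroxy-6,8-bis(3-methylbut-2-enyl)chromen-4-one | CC(C)=CCc1c(O)c(CC=C(C)C)c2occ(-c3ccc(O[Si](C(C)C)(C(C)C)C(C)C)cc3O[Si](C(C)C)(C(C)C)C(C)C)c(=O)c2c1O | intermediate
23 | 3-(2,4-dihydroxyphenyl)-5,7-dihydroxy-6,8-bis(3-methylbut-2-enyl)chromen-4-one | CC(C)=CCc1c(O)c(CC=C(C)C)c2occ(-c3ccc(O)cc3O)c(=O)c2c1O | target

## Step count and least certain steps

Total: 11 steps. Longest linear sequence: 7 steps (steps 1–4, then 9–11; the boronate branch, steps 5–8 then 9–11, is equally long).

**Step 9 (key step).** The most likely failure is slow transmetalation of the hindered alkenylboronate to the crowded aroylpalladium intermediate. The acyl complex could then be hydrolysed to the benzoic acid, the enol ether boronate could suffer protodeboronation, or direct coupling without CO could take over. The fallback avoids palladium and CO altogether. It sets out from 7 and 16 and comes back at 20. Lithiation of 7 as in step 4 (giving 8) and quenching with DMF at −78 °C should give 2,4,6-tris(methoxymethoxy)-3,5-bis(3-methylbut-2-enyl)benzaldehyde F1. Vinyllithium 17, made from 16 as in step 8, is then added to F1 at −78 °C to give (Z)-2-[2,4-bis(triisopropylsilyloxy)phenyl]-3-methoxy-1-[2,4,6-tris(methoxymethoxy)-3,5-bis(3-methylbut-2-enyl)phenyl]prop-2-en-1-ol F2 as a racemate. Oxidation of this benzylic, allylic alcohol with MnO2 in CH2Cl2 under neutral conditions should give 20.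

**Step 8.** The danger is β-elimination of LiOMe to the arylalkyne from any vinyllithium in which lithium and methoxy are anti, and migration of silicon from the ortho oxygen to carbon if the anion is allowed to warm. The fallback sets out from 16 and comes back at 18 without an organolithium: palladium-catalysed Miyaura borylation with B2pin2, PdCl2(dppf) and KOAc in 1,4-dioxane at 80 °C, which retains the alkene geometry and accepts either isomer of the bromide. No new compound arises (F0).

**Step 10.** The danger is acid-catalysed addition of the C5 or C7 hydroxyl to a neighbouring prenyl alkene (chroman formation) before the last acetal has gone, together with slow loss of a silyl group. The fallback separates deprotection from ring closure and uses no protic acid. It sets out from 20 and comes back at 22. Thiolysis of the acetals with ZnBr2 and n-PrSH in CH2Cl2 at 0 °C should give 21, which is isolated. Ring C is then closed by phenoxide conjugate addition–elimination with Et3N in toluene at 50 °C. No new compound arises (F0).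

**Step 7.** The danger is competing electrophilic bromination of the electron-rich ring B, loss of a silyl group to adventitious HBr, and incomplete control of the alkene geometry. The fallback sets out from 14 and comes back at 16. Bromomethoxylation with N-bromosuccinimide in MeOH at −20 °C should give 1-(1-bromo-2,2-dimethoxyethyl)-2,4-bis(triisopropylsilyloxy)benzene F3, a stable acetal that can be purified. Elimination of methanol with Me3SiOTf and i-Pr2NEt in CH2Cl2 at 0 °C then gives 16. Should the other geometric isomer of 16 predominate by either route, the borylation fallback of step 8 would carry it through, since ring closure in step 10 does not depend on the geometry.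

## Further compounds

F1 | step 9 | 2,4,6-tris(methoxymethoxy)-3,5-bis(3-methylbut-2-enyl)benzaldehyde | O=Cc1c(OCOC)c(CC=C(C)C)c(OCOC)c(CC=C(C)C)c1OCOC
F2 | step 9 | (Z)-2-[2,4-bis(triisopropylsilyloxy)phenyl]-3-methoxy-1-[2,4,6-tris(methoxymethoxy)-3,5-bis(3-methylbut-2-enyl)phenyl]prop-2-en-1-ol (racemic) | CO/C=C(\C(O)c1c(OCOC)c(CC=C(C)C)c(OCOC)c(CC=C(C)C)c1OCOC)c1ccc(O[Si](C(C)C)(C(C)C)C(C)C)cc1O[Si](C(C)C)(C(C)C)C(C)C
F0 | step 8 | none | none
F0 | step 10 | none | none
F3 | step 7 | 1-(1-bromo-2,2-dimethoxyethyl)-2,4-bis(triisopropylsilyloxy)benzene (racemic) | COC(OC)C(Br)c1ccc(O[Si](C(C)C)(C(C)C)C(C)C)cc1O[Si](C(C)C)(C(C)C)C(C)C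
A1 | alternative 1 | 3-[2,4-bis(methoxymethoxy)phenyl]-5-hydroxy-6,8-bis(3-methylbut-2-enyl)-7-(triisopropylsilyloxy)chromen-4-one | CC(C)=CCc1c(O[Si](C(C)C)(C(C)C)C(C)C)c(CC=C(C)C)c2occ(-c3ccc(OCOC)cc3OCOC)c(=O)c2c1O
A2 | alternative 1 | 1-{5-[2,4-bis(methoxymethoxy)phenyl]-4-oxopyran-2-yl}-2-diazo-5-methylhex-4-en-1-one | CC(C)=CCC(=[N+]=[N-])C(=O)c1cc(=O)c(-c2ccc(OCOC)cc2OCOC)co1
A3 | alternative 1 | triisopropyl(5-methylhex-4-en-1-ynyloxy)silane | CC(C)=CCC#CO[Si](C(C)C)(C(C)C)C(C)C
A4 | alternative 2 | 3-[2,4-bis(methoxymethoxy)phenyl]-5,7-dihydroxy-6,8-bis(3-methylbut-2-enyl)chromen-4-one | CC(C)=CCc1c(O)c(CC=C(C)C)c2occ(-c3ccc(OCOC)cc3OCOC)c(=O)c2c1O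
A5 | alternative 2 | 3-[2,4-bis(methoxymethoxy)phenyl]-5,7-bis(2-methylbut-3-en-2-yloxy)chromen-4-one | C=CC(C)(C)Oc1cc(OC(C)(C)C=C)c2c(=O)c(-c3ccc(OCOC)cc3OCOC)coc2c1
A6 | alternative 3 | 2-[2,4-bis(methoxymethoxy)phenyl]-1-[2,4,6-trihydroxy-3,5-bis(3-methylbut-2-enyl)phenyl]ethanone | CC(C)=CCc1c(O)c(CC=C(C)C)c(O)c(C(=O)Cc2ccc(OCOC)cc2OCOC)c1O
A7 | alternative 3 | methyl 8-[2,4-bis(methoxymethoxy)phenyl]-2,4-bis(3-methylbut-2-enyl)-3,5,7-trioxooctanoate | COC(=O)C(CC=C(C)C)C(=O)C(CC=C(C)C)C(=O)CC(=O)Cc1ccc(OCOC)cc1OCOC
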